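**Retrosynthetic overview**
1. Ring A (C1–C5, C10) is cut last, at C10–C5: a tertiary C10 radical, released from a tert-alkyl oxalate (either C10 epimer), closes 6-exo onto a C5=C6 alkenyl boronate, whose C–B bond becomes the C6–OH.
2. Enabling feature: C10 is the spiro carbon shared by ring A and the δ-lactone (C7–O–C20–C10–C9–C8) and is flanked by C20–O, so it is built from a ketone (C20 and C1 added in turn) and carries a carbinol that serves as radical precursor; the lactone is cis-fused to the bicyclo[3.2.1]octane (rings C/D), which leaves only the C10 face syn to H-9 open.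
3. δ-Lactone: C10 carboxyl → β-keto sulfoxonium ylide → O-alkylation by the C7 carboxyl. Ring D: 5-exo vinyl-radical closure C16→C13. Ring C: catalytic asymmetric Diels–Alder (C9–C11, C8–C14), then C8 alkylation.
4. Side chain (C1–C6, C18, C19): geraniol → asymmetric epoxidation → epoxy silyl ether rearrangement (sets C4) → C1 Grignard reagent, added to the C10 ketone.
5. Order of ring formation: C → lactone → D → A; then C6–B oxidation, C15 allylic oxidation, desilylation.

Key step: step 18

Remark: mono-tert-butyl fumarate (1) is treated as a purchasable building block; locants C1–C20 are those of the ent-kaurane skeleton of the target (C7 lactone carbonyl, C8/C13 bridgeheads, C15 ketone, C16=C17, C20 lactone CH2).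

**Route**

Step 1
Reactants: 1 mono-tert-butyl fumarate; 2 oxazolidin-2-one
Product: 4 tert-butyl (E)-4-oxo-4-(2-oxooxazolidin-3-yl)but-2-enoate, via mixed pivalic anhydride 3 (not isolated)
Conditions: PivCl, Et3N, THF, −20 °C; then 2, LiCl, −20 °C → rt
Reagents that add atoms: none
Why: One-pot mixed-anhydride N-acylation of the oxazolidinone gives the two-point-binding acyl imide without touching the E-alkene.

Step 2
Reactants: 4 tert-butyl (E)-4-oxo-4-(2-oxooxazolidin-3-yl)but-2-enoate; 5 (E)-1-acetoxybuta-1,3-diene (commercial E/Z mixture, only E reacts)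
Product: 6 tert-butyl 3-acetoxy-2-(2-oxooxazolidine-3-carbonyl)cyclohex-4-ene-1-carboxylate (1,2-trans; 2,3-cis; C9 S)
Conditions: [Cu((S,S)-t-Bu-box)](SbF6)2 (10 mol%), CH2Cl2, −20 °C → rt
Reagents that add atoms: none
Why: Cu(II)–bis(oxazoline)-catalysed Diels–Alder reaction of the chelated s-cis imide, which should react endo at its open Cα Re face (the sense expected for acrylimides with this ligand) to set C9 and the cis C11–O, while the activated imide fixes the regiochemistry (C9–C11, C8–C14); the C8 centre formed here is erased in step 5.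

Step 3
Reactants: 6 Diels–Alder adduct
Product: 8 6-(tert-butoxycarbonyl)-2-hydroxycyclohex-3-ene-1-carboxylic acid (1,2-cis; 1,6-trans), via acetoxy acid 7 (not isolated)
Conditions: LiOH·H2O (4 equiv), 30% H2O2, THF/H2O, 0 °C → rt; Na2SO3 work-up
Reagents that add atoms: hydrogen peroxide, OO
Why: Hydroperoxide cleavage of the N-acyl oxazolidinone followed by saponification of the secondary acetate should leave the hindered tert-butyl ester intact and cannot epimerise C9 once it is a carboxylate.

Step 4
Reactants: 8 hydroxy acid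
Product: 10 6-(tert-butoxycarbonyl)-2-(triisopropylsilyloxy)cyclohex-3-ene-1-carboxylic acid (1,2-cis; 1,6-trans), via silyl ester 9 (not isolated)
Conditions: TIPSOTf (2.5 equiv), 2,6-lutidine, CH2Cl2, 0 °C; then K2CO3, MeOH/H2O, rt
Reagents that add atoms: triisopropylsilyl triflate, CC(C)[Si](OS(=O)(=O)C(F)(F)F)(C(C)C)C(C)C
Why: Silylation of the secondary alcohol with the silyl triflate, the silyl ester formed alongside being cleaved by mild basic hydrolysis.

Step 5
Reactants: 10 silyl ether acid; 11 2,3-dibromopropene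
Product: 13 6-(2-bromoallyl)-6-(tert-butoxycarbonyl)-2-(triisopropylsilyloxy)cyclohex-3-ene-1-carboxylic acid (CO2H, OTIPS and CO2tBu all cis), via dilithium dianion 12 (not isolated)
Conditions: LDA (2.3 equiv), THF/DMPU, −78 → −40 °C; then 11, −78 → 0 °C
Reagents that add atoms: none
Why: Ester-enolate alkylation within a carboxylate/enolate dianion removes only C8–H (so the C11 silyloxy group cannot be eliminated), and the allylic bromide should attack the C8 enolate anti to the C9 carboxylate and the C11 silyl ether, which sets the C8 quaternary centre with the ester cis to the C10 carboxyl.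

Step 6
Reactants: 13 alkylated acid
Product: 15 β-keto dimethylsulfoxonium ylide of 13 (C10 ketone, C20 ylide carbon), via acyl imidazole 14 (not isolated)
Conditions: CDI, THF, rt; then CH2=S(O)Me2 (preformed from Me3S(O)I and KOtBu, 3 equiv), THF, 0 °C → rt
Reagents that add atoms: trimethylsulfoxonium iodide, C[S+](C)(C)=O.[I-]
Why: C-Acylation of dimethylsulfoxonium methylide (the Corey–Chaykovsky reagent) by the activated acid gives the stabilised keto ylide that brings in C20 as a latent electrophile.

Step 7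
Reactants: 15 β-keto sulfoxonium ylide
Product: 16 8a-(2-bromoallyl)-5-(triisopropylsilyloxy)-4a,5,8,8a-tetrahydro-1H-isochromene-1,4(3H)-dione (cis-fused; 5-O cis to the lactone)
Conditions: TFA, CH2Cl2, 0 °C → rt
Reagents that add atoms: none
Why: Acid cleaves the tert-butyl ester and C-protonates the ylide, and the carboxyl oxygen should then displace DMSO from the α-keto CH2–S+ carbon (6-exo-tet O-alkylation) to close the cis-fused δ-lactone without change at C8 or C9.

Step 8
Reactants: 16 monocyclic keto lactone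
Product: 17 tricyclic keto lactone (16-methylene bicyclo[3.2.1]octane fused at C8–C9 to the 7,20-lactone; C10 ketone; C11–OTIPS)
Conditions: Bu3SnH (slow addition), AIBN, PhH, 80 °C
Reagents that add atoms: none
Why: Tin-hydride vinyl-radical cyclisation (5-exo-trig) of the 2-bromoallyl group onto the ring alkene, in which the C8–C15 tether forces C16 to bond to C13 on the same face, sets C13 and gives the bridged ring D with its exocyclic methylene.

Step 9
Reactants: 18 geraniol
Product: 19 (2R,3R)-2,3-epoxygeraniol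
Conditions: Ti(OiPr)4 (5 mol%), D-(−)-diethyl tartrate (7 mol%), t-BuOOH, 4 Å MS, CH2Cl2, −20 °C
Reagents that add atoms: tert-butyl hydroperoxide, CC(C)(C)OO
Why: Sharpless asymmetric epoxidation of the allylic alcohol, the D-tartrate delivering oxygen to the face that gives the (2R,3R) epoxide and leaving the remote alkene alone.

Step 10
Reactants: 19 (2R,3R)-2,3-epoxygeraniol
Product: 20 (2R,3R)-2,3-epoxygeranyl tert-butyldimethylsilyl ether
Conditions: TBSCl, imidazole, DMF, 0 °C → rt
Reagents that add atoms: tert-butyldimethylsilyl chloride, CC(C)(C)[Si](C)(C)Cl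
Why: Standard silylation of the primary alcohol provides the migrating siloxymethyl group for the next step.

Step 11
Reactants: 20 epoxy silyl ether
Product: 21 (R)-2-[(tert-butyldimethylsilyloxy)methyl]-2,6-dimethylhept-5-enal
Conditions: methylaluminium bis(4-bromo-2,6-di-tert-butylphenoxide) (2 equiv), CH2Cl2, −78 °C
Reagents that add atoms: none
Why: Aluminium-promoted rearrangement of the epoxy silyl ether (semipinacol type), in which the epoxide opens at the tertiary carbon and the siloxymethyl group migrates anti to the leaving oxygen, should transfer the epoxide configuration with inversion to the new quaternary centre (future C4).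

Step 12
Reactants: 21 (R)-aldehyde
Product: 22 dimethyl acetal of 21
Conditions: MeOSiMe3, TMSOTf (5 mol%), CH2Cl2, −78 °C
Reagents that add atoms: methoxytrimethylsilane, CO[Si](C)(C)C
Why: Silyl-triflate-catalysed aprotic acetalisation masks the neopentyl aldehyde without loss of the silyl ether.

Step 13
Reactants: 22 acetal
Product: 23 (R)-5,5-dimethoxy-4-[(tert-butyldimethylsilyloxy)methyl]-4-methylpentan-1-ol
Conditions: O3, CH2Cl2/MeOH, −78 °C; then NaBH4, −78 °C → rt
Reagents that add atoms: ozone, [O-][O+]=O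
Why: Ozonolysis with reductive work-up cuts the trisubstituted alkene to the primary alcohol (future C1).

Step 14
Reactants: 23 alcohol
Product: 24 bromide of 23
Conditions: CBr4, PPh3, 2,6-lutidine, CH2Cl2, 0 °C
Reagents that add atoms: carbon tetrabromide, BrC(Br)(Br)Br
Why: Appel bromination of the unhindered primary alcohol under buffered conditions that keep the acetal.

Step 15
Reactants: 24 bromide; 17 tricyclic keto lactone
Product: 27 methyl oxalate of the C10 tertiary carbinol (both C10 epimers; acetal side chain), via Grignard reagent 25 (not isolated), via bromomagnesium alkoxide 26 (not isolated)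
Conditions: Mg, THF, 40 °C; then 17, LaCl3·2LiCl, THF, −78 °C; then ClC(O)CO2Me, −78 → 0 °C
Reagents that add atoms: methyl chlorooxoacetate, COC(=O)C(=O)Cl
Why: Lanthanide-promoted Grignard 1,2-addition to the α-acyloxy ketone (far more electrophilic than the neopentyl lactone) followed by acylation of the tertiary alkoxide in the same flask, before it can attack the lactone; the C10 configuration is left uncontrolled because step 18 erases it.

Step 16
Reactants: 27 acetal oxalate
Product: 28 aldehyde oxalate (C5 aldehyde on the quaternary C4)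
Conditions: Amberlyst-15, acetone, rt
Reagents that add atoms: none
Why: Acid-catalysed transacetalisation to acetone frees the aldehyde without water, so the oxalate, the lactone and both silyl ethers should survive.

Step 17
Reactants: 28 aldehyde oxalate; 29 2-(dichloromethyl)-4,4,5,5-tetramethyl-1,3,2-dioxaborolane
Product: 30 (E)-alkenyl pinacol boronate oxalate (C5=C6–B)
Conditions: CrCl2 (8 equiv), LiI, THF, rt
Reagents that add atoms: none
Why: Takai–Utimoto olefination with the gem-dichromium boryl reagent converts the hindered aldehyde into the (E)-alkenyl boronate under conditions that leave esters, lactone and alkenes alone.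

Step 18
Reactants: 30 (E)-alkenyl boronate oxalate
Product: 32 ring-A boronate (C10 spiro centre and C5 set; C6–Bpin), via caesium oxalate 31 (not isolated)
Conditions: CsOH·H2O (1.0 equiv), THF/H2O, 0 °C, then evaporate; Ir[dF(CF3)ppy]2(dtbbpy)PF6 (2 mol%), H2O (10 equiv), DME/DMF 3:1 (5 mM), blue LEDs, 40 °C
Reagents that add atoms: none
Why: Proposed new method: excited Ir(III) oxidises the caesium oxalate, loss of two CO2 gives the planar tertiary C10 radical from both C10 epimers of 31 (a stereoconvergent entry), this radical adds 6-exo-trig to C5 of the (E)-alkenyl boronate, and the α-boryl C6 radical is then reduced by Ir(II) and protonated by water. The closest known reactions are the photoredox Giese additions of tert-alkyl oxalate radicals to electron-poor alkenes and the decarboxylative radical additions to vinyl boronic esters that end by the same reductive radical–polar crossover; their combination, on an alkenyl boronate and in an intramolecular sense, is what is new. Ring A (C1–C5, C10) closes in the 6-exo-trig mode through a chair transition state, helped by the gem-disubstituted C4 in the tether. C10 is set by approach of the acceptor to the face of the radical syn to H-9, the only open face of the lactone cis-fused to the bicyclo[3.2.1]octane (the other is covered by C11–OTIPS and the underside of ring C), which places C9 equatorial and C20 axial on the new chair; C5 is set by the equatorial CH=CH–B unit in that chair, and the preformed C4 centre then carries its methyl axial and the larger CH2OTBS equatorial, the matched arrangement. The step needs the 6-exo closure to outrun reduction or elimination of the C10 radical and any attack on the distant C16=C17 alkene, which high dilution, the short tether, the Thorpe–Ingold effect at C4 and the radical-stabilising boron substituent should secure.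

Step 19
Reactants: 32 ring-A boronate
Product: 33 C6 primary alcohol (11-OTIPS, 18-OTBS, 16-ene, C15 H2)
Conditions: NaBO3·4H2O, THF/H2O, rt
Reagents that add atoms: sodium perborate, [Na+].OO[B-](O)(O)O
Why: Perborate oxidation of the alkyl boronate with retention gives the C6 alcohol under conditions mild enough for the lactone.

Step 20
Reactants: 33 C6 alcohol
Product: 34 C15 allylic alcohol (one C15 epimer expected; centre removed in step 21)
Conditions: SeO2 (0.5 equiv), t-BuOOH, CH2Cl2, rt
Reagents that add atoms: tert-butyl hydroperoxide, CC(C)(C)OO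
Why: Selenium dioxide allylic oxidation (ene reaction then [2,3]-shift) can only engage C15, because the other allylic position is the C13 bridgehead.

Step 21
Reactants: 34 C15 allylic alcohol
Product: 35 15-oxo-16-ene bis-silyl ether (free C6–OH)
Conditions: MnO2, CH2Cl2, rt
Reagents that add atoms: none
Why: Manganese dioxide oxidises only the allylic secondary alcohol and leaves the saturated primary C6 alcohol alone.

Step 22
Reactants: 35 enone bis-silyl ether
Product: 36 target compound
Conditions: HF·pyridine, THF/pyridine, 0 °C → rt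
Reagents that add atoms: none
Why: Fluoride-mediated cleavage of the primary TBS and secondary TIPS ethers under buffered acidic conditions should spare the lactone and the α-methylene ketone.

**Compound list**
1 | mono-tert-butyl fumarate | CC(C)(C)OC(=O)/C=C/C(=O)O | starting material
2 | oxazolidin-2-one | O=C1NCCO1 | starting material
3 | (E)-4-tert-butoxy-4-oxobut-2-enoic pivalic anhydride | CC(C)(C)OC(=O)/C=C/C(=O)OC(=O)C(C)(C)C | intermediate
4 | tert-butyl (E)-4-oxo-4-(2-oxooxazolidin-3-yl)but-2-enoate | CC(C)(C)OC(=O)/C=C/C(=O)N1CCOC1=O | intermediate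
5 | (E)-1-acetoxybuta-1,3-diene | CC(=O)O/C=C/C=C | starting material
6 | tert-butyl 3-acetoxy-2-(2-oxooxazolidine-3-carbonyl)cyclohex-4-ene-1-carboxylate (1,2-trans; 2,3-cis) | CC(C)(C)OC(=O)[C@@H]1CC=C[C@@H](OC(C)=O)[C@H]1C(=O)N1CCOC1=O | intermediate
7 | 2-acetoxy-6-(tert-butoxycarbonyl)cyclohex-3-ene-1-carboxylic acid (1,2-cis; 1,6-trans) | CC(C)(C)OC(=O)[C@@H]1CC=C[C@@H](OC(C)=O)[C@H]1C(=O)O | intermediate
8 | 6-(tert-butoxycarbonyl)-2-hydroxycyclohex-3-ene-1-carboxylic acid (1,2-cis; 1,6-trans) | CC(C)(C)OC(=O)[C@@H]1CC=C[C@@H](O)[C@H]1C(=O)O | intermediate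
9 | triisopropylsilyl ester of 10 | CC(C)(C)OC(=O)[C@@H]1CC=C[C@@H](O[Si](C(C)C)(C(C)C)C(C)C)[C@H]1C(=O)O[Si](C(C)C)(C(C)C)C(C)C | intermediate
10 | 6-(tert-butoxycarbonyl)-2-(triisopropylsilyloxy)cyclohex-3-ene-1-carboxylic acid (1,2-cis; 1,6-trans) | CC(C)(C)OC(=O)[C@@H]1CC=C[C@@H](O[Si](C(C)C)(C(C)C)C(C)C)[C@H]1C(=O)O | intermediate
11 | 2,3-dibromopropene | C=C(Br)CBr | starting material
12 | dilithium carboxylate ester enolate of 10 | [Li+].[Li+].CC(C)(C)OC([O-])=C1CC=C[C@@H](O[Si](C(C)C)(C(C)C)C(C)C)[C@H]1C(=O)[O-] | intermediate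
13 | 6-(2-bromoallyl)-6-(tert-butoxycarbonyl)-2-(triisopropylsilyloxy)cyclohex-3-ene-1-carboxylic acid (CO2H, OTIPS, CO2tBu all cis) | CC(C)(C)OC(=O)[C@@]1(CC(Br)=C)CC=C[C@@H](O[Si](C(C)C)(C(C)C)C(C)C)[C@H]1C(=O)O | intermediate
14 | N-acyl imidazole of 13 | CC(C)(C)OC(=O)[C@@]1(CC(Br)=C)CC=C[C@@H](O[Si](C(C)C)(C(C)C)C(C)C)[C@H]1C(=O)n1ccnc1 | intermediate
15 | β-keto dimethylsulfoxonium ylide of 13 | CC(C)(C)OC(=O)[C@@]1(CC(Br)=C)CC=C[C@@H](O[Si](C(C)C)(C(C)C)C(C)C)[C@H]1C(=O)C=S(C)(C)=O | intermediate
16 | 8a-(2-bromoallyl)-5-(triisopropylsilyloxy)-4a,5,8,8a-tetrahydro-1H-isochromene-1,4(3H)-dione (cis-fused) | C=C(Br)C[C@]12CC=C[C@@H](O[Si](C(C)C)(C(C)C)C(C)C)[C@H]1C(=O)COC2=O | intermediate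
17 | tricyclic keto lactone (16-methylene bicyclo[3.2.1]octane, 7,20-lactone, C10 ketone, 11-OTIPS) | C=C1C[C@]23C[C@H]1C[C@@H](O[Si](C(C)C)(C(C)C)C(C)C)[C@H]2C(=O)COC3=O | intermediate
18 | geraniol | CC(C)=CCC/C(C)=C/CO | starting material
19 | (2R,3R)-2,3-epoxygeraniol | CC(C)=CCC[C@@]1(C)O[C@@H]1CO | intermediate
20 | (2R,3R)-2,3-epoxygeranyl TBS ether | CC(C)=CCC[C@@]1(C)O[C@@H]1CO[Si](C)(C)C(C)(C)C | intermediate
21 | (R)-2-[(tert-butyldimethylsilyloxy)methyl]-2,6-dimethylhept-5-enal | CC(C)=CCC[C@](C)(CO[Si](C)(C)C(C)(C)C)C=O | intermediate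
22 | dimethyl acetal of 21 | CC(C)=CCC[C@](C)(CO[Si](C)(C)C(C)(C)C)C(OC)OC | intermediate
23 | 5,5-dimethoxy-4-[(tert-butyldimethylsilyloxy)methyl]-4-methylpentan-1-ol | OCCC[C@](C)(CO[Si](C)(C)C(C)(C)C)C(OC)OC | intermediate
24 | bromide of 23 | BrCCC[C@](C)(CO[Si](C)(C)C(C)(C)C)C(OC)OC | intermediate
25 | Grignard reagent of 24 | Br[Mg]CCC[C@](C)(CO[Si](C)(C)C(C)(C)C)C(OC)OC | intermediate
26 | bromomagnesium C10 alkoxide (both C10 epimers) | C=C1C[C@]23C[C@H]1C[C@@H](O[Si](C(C)C)(C(C)C)C(C)C)[C@H]2C(CCC[C@](C)(CO[Si](C)(C)C(C)(C)C)C(OC)OC)(O[Mg]Br)COC3=O | intermediate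
27 | C10 methyl oxalate with acetal side chain (both C10 epimers) | C=C1C[C@]23C[C@H]1C[C@@H](O[Si](C(C)C)(C(C)C)C(C)C)[C@H]2C(CCC[C@](C)(CO[Si](C)(C)C(C)(C)C)C(OC)OC)(OC(=O)C(=O)OC)COC3=O | intermediate
28 | C10 methyl oxalate with C5 aldehyde (both C10 epimers) | C=C1C[C@]23C[C@H]1C[C@@H](O[Si](C(C)C)(C(C)C)C(C)C)[C@H]2C(CCC[C@](C)(CO[Si](C)(C)C(C)(C)C)C=O)(OC(=O)C(=O)OC)COC3=O | intermediate
29 | 2-(dichloromethyl)-4,4,5,5-tetramethyl-1,3,2-dioxaborolane | ClC(Cl)B1OC(C)(C)C(C)(C)O1 | starting material
30 | C10 methyl oxalate with (E)-C5=C6–Bpin (both C10 epimers) | C=C1C[C@]23C[C@H]1C[C@@H](O[Si](C(C)C)(C(C)C)C(C)C)[C@H]2C(CCC[C@](C)(CO[Si](C)(C)C(C)(C)C)/C=C/B4OC(C)(C)C(C)(C)O4)(OC(=O)C(=O)OC)COC3=O | intermediate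
31 | caesium oxalate of 30 | C=C1C[C@]23C[C@H]1C[C@@H](O[Si](C(C)C)(C(C)C)C(C)C)[C@H]2C(CCC[C@](C)(CO[Si](C)(C)C(C)(C)C)/C=C/B4OC(C)(C)C(C)(C)O4)(OC(=O)C(=O)[O-])COC3=O.[Cs+] | intermediate
32 | ring-A boronate (6-Bpin, 11-OTIPS, 18-OTBS, 16-ene) | C=C1C[C@]23C[C@H]1C[C@@H](O[Si](C(C)C)(C(C)C)C(C)C)[C@H]2[C@@]1(CCC[C@](C)(CO[Si](C)(C)C(C)(C)C)[C@H]1CB4OC(C)(C)C(C)(C)O4)COC3=O | intermediate
33 | C6 alcohol (11-OTIPS, 18-OTBS, 16-ene) | C=C1C[C@]23C[C@H]1C[C@@H](O[Si](C(C)C)(C(C)C)C(C)C)[C@H]2[C@@]1(CCC[C@](C)(CO[Si](C)(C)C(C)(C)C)[C@H]1CO)COC3=O | intermediate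
34 | C15 allylic alcohol (C15 not assigned) | C=C1C(O)[C@]23C[C@H]1C[C@@H](O[Si](C(C)C)(C(C)C)C(C)C)[C@H]2[C@@]1(CCC[C@](C)(CO[Si](C)(C)C(C)(C)C)[C@H]1CO)COC3=O | intermediate
35 | 15-oxo-16-ene bis-silyl ether | C=C1C(=O)[C@]23C[C@H]1C[C@@H](O[Si](C(C)C)(C(C)C)C(C)C)[C@H]2[C@@]1(CCC[C@](C)(CO[Si](C)(C)C(C)(C)C)[C@H]1CO)COC3=O | intermediate
36 | CNP0152458.1 | C=C1C(=O)[C@]23C[C@H]1C[C@@H](O)[C@H]2[C@@]1(CCC[C@](C)(CO)[C@H]1CO)COC3=O | target

**Totals and risks**
Total step count: 22. Longest linear sequence: 16 steps (steps 1–8, then 15–22).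

Step 18 (labelled step): the C10 radical may be reduced or may eliminate before it adds to the hindered, only moderately activated alkenyl boronate, or the α-boryl radical may not be reduced, so that the chain stalls. The fallback uses a documented acceptor class; it sets out from 28 and returns at 33. Aldehyde 28 is condensed with diethyl (phenylsulfonylmethyl)phosphonate (LiCl, DBU, Horner–Wadsworth–Emmons) to the (E)-vinyl sulfone oxalate F1. CsOH gives its caesium oxalate F2, and the same Ir/blue-light conditions, now an oxalate Giese cyclisation onto a vinyl sulfone, should give the ring-A sulfone F3. Deprotonation α to sulfur (LDA, −78 °C) and oxidation with MoOPH (oxidative desulfonylation) gives the C6 aldehyde F4, which is reduced with NaBH4 to 33.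

Step 15: the Grignard reagent may enolise the ketone, and the new C10 alkoxide may attack the lactone carbonyl (ring contraction) before it is acylated. The fallback reverses the order of addition and lactonisation; it sets out from 15 and returns at 28. Ir-catalysed O–H insertion of ylide 15 into 4-methoxybenzyl alcohol gives the α-(4-methoxybenzyloxy) ketone F5. Chelation-assisted addition of Grignard reagent 25 gives the bromomagnesium alkoxide F6, flanked only by a tert-butyl ester, which is acylated in the flask with methyl chlorooxoacetate to the oxalate F7. TFA/anisole removes the PMB ether, the tert-butyl ester and the acetal and closes the δ-lactone to the monocyclic lactone aldehyde F8, and a reductive Heck cyclisation (Pd(OAc)2, PPh3, HCO2Na) then closes ring D to 28.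

Step 8: 6-endo closure or rearrangement of the radical to the bicyclo[2.2.2]octane isomer, or direct reduction of the vinyl radical, may erode the yield. The fallback sets out from 16 and returns at 17: a reductive Heck cyclisation (Pd(OAc)2, PPh3, HCO2Na, DMF, 80 °C; 5-exo syn-carbopalladation, then hydride capture), which makes no new compound.

Further compounds
F1 | step 18 | C10 methyl oxalate with (E)-vinyl phenyl sulfone side chain (both C10 epimers) | C=C1C[C@]23C[C@H]1C[C@@H](O[Si](C(C)C)(C(C)C)C(C)C)[C@H]2C(CCC[C@](C)(CO[Si](C)(C)C(C)(C)C)/C=C/S(=O)(=O)c4ccccc4)(OC(=O)C(=O)OC)COC3=O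
F2 | step 18 | caesium oxalate of F1 | C=C1C[C@]23C[C@H]1C[C@@H](O[Si](C(C)C)(C(C)C)C(C)C)[C@H]2C(CCC[C@](C)(CO[Si](C)(C)C(C)(C)C)/C=C/S(=O)(=O)c4ccccc4)(OC(=O)C(=O)[O-])COC3=O.[Cs+]
F3 | step 18 | ring-A C6 phenyl sulfone | C=C1C[C@]23C[C@H]1C[C@@H](O[Si](C(C)C)(C(C)C)C(C)C)[C@H]2[C@@]1(CCC[C@](C)(CO[Si](C)(C)C(C)(C)C)[C@H]1CS(=O)(=O)c4ccccc4)COC3=O
F4 | step 18 | ring-A C6 aldehyde | C=C1C[C@]23C[C@H]1C[C@@H](O[Si](C(C)C)(C(C)C)C(C)C)[C@H]2[C@@]1(CCC[C@](C)(CO[Si](C)(C)C(C)(C)C)[C@H]1C=O)COC3=O
F5 | step 15 | α-(4-methoxybenzyloxy) ketone | CC(C)(C)OC(=O)[C@@]1(CC(Br)=C)CC=C[C@@H](O[Si](C(C)C)(C(C)C)C(C)C)[C@H]1C(=O)COCc1ccc(OC)cc1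
F6 | step 15 | bromomagnesium C10 alkoxide of the tert-butyl ester (both C10 epimers) | CC(C)(C)OC(=O)[C@@]1(CC(Br)=C)CC=C[C@@H](O[Si](C(C)C)(C(C)C)C(C)C)[C@H]1C(CCC[C@](C)(CO[Si](C)(C)C(C)(C)C)C(OC)OC)(O[Mg]Br)COCc1ccc(OC)cc1
F7 | step 15 | C10 methyl oxalate of the tert-butyl ester (both C10 epimers) | CC(C)(C)OC(=O)[C@@]1(CC(Br)=C)CC=C[C@@H](O[Si](C(C)C)(C(C)C)C(C)C)[C@H]1C(CCC[C@](C)(CO[Si](C)(C)C(C)(C)C)C(OC)OC)(OC(=O)C(=O)OC)COCc1ccc(OC)cc1
F8 | step 15 | monocyclic lactone oxalate aldehyde (both C10 epimers) | C=C(Br)C[C@]12CC=C[C@@H](O[Si](C(C)C)(C(C)C)C(C)C)[C@H]1C(CCC[C@](C)(CO[Si](C)(C)C(C)(C)C)C=O)(OC(=O)C(=O)OC)COC2=O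
F0 | step 8 | none | none
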